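**Strategy.** Everything rests on cutting the C2–C3 bond of the dihydropyran ring of the chroman. The key step exploits that C2 is quaternary and bonded to O1, hence a stabilised tertiary α-aryloxy radical, while C3–C4 can be a vinyl group on C4a. The precursor is a 2-(2-vinylaryloxy)-2-methylpropanoic acid. Reductive photodecarboxylation of its N-acyloxyphthalimide releases the C2 radical, which closes the ring 6-endo onto the styrene in one operation, CO2 being a traceless activator. The resulting chroman aldehyde is condensed with a 3-aryltetronic acid that carries the (R)-epoxide from a Shi epoxidation, and neutral deallylation ends the route.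

Key step: step 5

Assumption: the D-fructose-derived Shi ketone is taken to give the (R)-oxirane from the 3-methylbut-2-enyl group, as its spiro transition-state model predicts for trisubstituted alkenes; compounds 1, 2, 4, 6, 9, 12, 13 and 17 are taken as commercial.

**Step 1**
Reactants: 1 5-bromo-2,4-dihydroxybenzaldehyde; 2 ethyl 2-bromo-2-methylpropanoate
Product: 3 ethyl 2-(2-bromo-4-formyl-5-hydroxyphenoxy)-2-methylpropanoate
Conditions: K2CO3 (1.2 equiv), DMF, 60 °C
Reagents that add atoms: ethyl 2-bromo-2-methylpropanoate, CCOC(=O)C(C)(C)Br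
Why: Williamson etherification, in which the 4-hydroxyl (para to the formyl group, more acidic and not hydrogen-bonded) should be alkylated selectively while the 2-hydroxyl stays locked in its hydrogen bond to the aldehyde.

**Step 2**
Reactants: 3 ethyl 2-(2-bromo-4-formyl-5-hydroxyphenoxy)-2-methylpropanoate; 4 4,4,5,5-tetramethyl-2-vinyl-1,3,2-dioxaborolane
Product: 5 ethyl 2-(4-formyl-5-hydroxy-2-vinylphenoxy)-2-methylpropanoate
Conditions: Pd(OAc)2 (3 mol%), SPhos (6 mol%), K3PO4, dioxane/H2O, 80 °C
Reagents that add atoms: 4,4,5,5-tetramethyl-2-vinyl-1,3,2-dioxaborolane, C=CB1OC(C)(C)C(C)(C)O1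
Why: Suzuki–Miyaura coupling of the hindered aryl bromide with a vinylboronate, which tolerates the free phenol, the aldehyde and the hindered ester under phosphate base.

**Step 3**
Reactants: 5 ethyl 2-(4-formyl-5-hydroxy-2-vinylphenoxy)-2-methylpropanoate; 6 allyl bromide
Product: 7 ethyl 2-[5-(allyloxy)-4-formyl-2-vinylphenoxy]-2-methylpropanoate
Conditions: K2CO3, DMF, 50 °C
Reagents that add atoms: allyl bromide, C=CCBr
Why: Williamson allylation of the remaining phenol; the allyl ether should survive the radical, alkoxide and amidine steps and leave later under neutral conditions.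

**Step 4**
Reactants: 7 ethyl 2-[5-(allyloxy)-4-formyl-2-vinylphenoxy]-2-methylpropanoate
Product: 8 2-[5-(allyloxy)-4-formyl-2-vinylphenoxy]-2-methylpropanoic acid
Conditions: LiOH·H2O, THF/MeOH/H2O, rt; then 1 M HCl to pH 3
Reagents that add atoms: lithium hydroxide, [Li+].[OH-]
Why: Saponification of the ethyl ester, to which the non-enolisable aldehyde, the allyl ether and the styrene should be inert at room temperature.

**Step 5**
Reactants: 8 2-[5-(allyloxy)-4-formyl-2-vinylphenoxy]-2-methylpropanoic acid; 9 N-hydroxyphthalimide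
Product: 11 7-(allyloxy)-2,2-dimethylchroman-6-carbaldehyde, via N-acyloxyphthalimide ester 10 (not isolated)
Conditions: DIC, DMAP (cat.), CH2Cl2, rt; then Hantzsch ester (1.5 equiv), Ru(bpy)3(PF6)2 (1 mol%), CH2Cl2 (0.01 M), 450 nm LEDs, rt
Reagents that add atoms: none
Why: The Hantzsch ester reductively quenches the photoexcited ruthenium complex, whose reduced form passes one electron to the N-acyloxyphthalimide, and N–O cleavage with loss of CO2 gives the tertiary α-aryloxy radical at C2. This nucleophilic radical adds to the terminal carbon of the ortho vinyl group, forming the C2–C3 bond and closing the dihydropyran ring in the 6-endo-trig mode, and the benzylic C4 radical is then quenched by hydrogen transfer from the Hantzsch ester. The closest known reaction type is the visible-light reductive decarboxylative Giese addition and radical cyclisation of redox-active esters. No stereocenter is formed. The step needs 6-endo over 5-exo closure, which the substrate should secure because attack at the terminal CH2 is unhindered, keeps the styrene conjugated and gives a benzylic radical, whereas 5-exo attack would need the vinyl group twisted out of the arene plane and would give a primary radical. High dilution should keep the radical from adding to a second styrene, and the allyl ether and the aldehyde are out of reach of, or unreactive toward, the radical.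

**Step 6**
Reactants: 12 methyl 2-(3-bromo-4-hydroxyphenyl)acetate; 13 tributyl(3-methylbut-2-en-1-yl)stannane
Product: 14 methyl 2-[4-hydroxy-3-(3-methylbut-2-en-1-yl)phenyl]acetate
Conditions: Pd(PPh3)4 (5 mol%), DMF, 100 °C
Reagents that add atoms: tributyl(3-methylbut-2-en-1-yl)stannane, CCCC[Sn](CCCC)(CCCC)CC=C(C)C
Why: Stille coupling under neutral conditions that tolerate the free phenol and the ester; reductive elimination from the less hindered terminus of the prenyl–palladium intermediate should give the linear 3-methylbut-2-enyl arene.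

**Step 7**
Reactants: 14 methyl 2-[4-hydroxy-3-(3-methylbut-2-en-1-yl)phenyl]acetate; 6 allyl bromide
Product: 15 methyl 2-[4-(allyloxy)-3-(3-methylbut-2-en-1-yl)phenyl]acetate
Conditions: K2CO3, acetone, reflux
Reagents that add atoms: allyl bromide, C=CCBr
Why: Williamson allylation of the phenol with a base too weak to enolise the arylacetate; the phenol must be capped before the epoxide is made next to it.

**Step 8**
Reactants: 15 methyl 2-[4-(allyloxy)-3-(3-methylbut-2-en-1-yl)phenyl]acetate
Product: 16 methyl 2-[4-(allyloxy)-3-{[(2R)-3,3-dimethyloxiran-2-yl]methyl}phenyl]acetate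
Conditions: 1,2:4,5-di-O-isopropylidene-β-D-erythro-2,3-hexodiulo-2,6-pyranose (D-fructose-derived Shi ketone, 0.3 equiv), Oxone (2KHSO5·KHSO4·K2SO4), K2CO3, Bu4NHSO4 (cat.), MeCN/dimethoxymethane/aq. Na2B4O7–Na2EDTA buffer (pH 10.5), 0 °C
Reagents that add atoms: potassium peroxymonosulfate (active component of Oxone), [K+].OOS([O-])(=O)=O
Why: Shi asymmetric epoxidation, in which the chiral dioxirane attacks the electron-rich trisubstituted alkene through the spiro transition state and should set the (R) centre under catalyst control, while the monosubstituted allyl ether alkene reacts far more slowly and the methyl ester survives at 0 °C.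

**Step 9**
Reactants: 16 methyl 2-[4-(allyloxy)-3-{[(2R)-3,3-dimethyloxiran-2-yl]methyl}phenyl]acetate; 17 methyl glycolate
Product: 19 3-[4-(allyloxy)-3-{[(2R)-3,3-dimethyloxiran-2-yl]methyl}phenyl]-4-hydroxyfuran-2(5H)-one, via glycolate diester 18 (not isolated)
Conditions: KOtBu (2.3 equiv), DMF, 0 °C to rt; then cold citrate buffer (pH 4)
Reagents that add atoms: methyl glycolate, COC(=O)CO
Why: Tandem transesterification–Dieckmann condensation, in which the glycolate alkoxide exchanges onto the arylacetate and the arylacetate enolate closes 5-exo-trig on the glycolate ester to give the tetronate, without touching the epoxide stereocenter.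

**Step 10**
Reactants: 19 3-[4-(allyloxy)-3-{[(2R)-3,3-dimethyloxiran-2-yl]methyl}phenyl]-4-hydroxyfuran-2(5H)-one; 11 7-(allyloxy)-2,2-dimethylchroman-6-carbaldehyde
Product: 21 (5Z)-3-[4-(allyloxy)-3-{[(2R)-3,3-dimethyloxiran-2-yl]methyl}phenyl]-5-{[7-(allyloxy)-2,2-dimethylchroman-6-yl]methylidene}-4-hydroxyfuran-2(5H)-one, via aldol adduct 20 (not isolated)
Conditions: DBU (3 equiv), MeCN, 60 °C; then cold citrate buffer (pH 4)
Reagents that add atoms: none
Why: Vinylogous aldol (Knoevenagel-type) condensation, in which the C5 dienolate of the tetronate adds to the aldehyde and E1cB loss of water gives the 5-arylidene; the reversible sequence should settle on the thermodynamically preferred Z isomer, with the aryl group on the side of the ring oxygen and away from the C4 oxygen.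

**Step 11**
Reactants: 21 (5Z)-3-[4-(allyloxy)-3-{[(2R)-3,3-dimethyloxiran-2-yl]methyl}phenyl]-5-{[7-(allyloxy)-2,2-dimethylchroman-6-yl]methylidene}-4-hydroxyfuran-2(5H)-one
Product: 22 (5Z)-3-[3-{[(2R)-3,3-dimethyloxiran-2-yl]methyl}-4-hydroxyphenyl]-4-hydroxy-5-[(7-hydroxy-2,2-dimethylchroman-6-yl)methylidene]furan-2(5H)-one
Conditions: Pd(PPh3)4 (5 mol%), morpholine (6 equiv), THF, rt; then cold citrate buffer (pH 4), rapid extraction
Reagents that add atoms: none
Why: Tsuji–Trost-type deallylation, in which zerovalent palladium ionises both aryl allyl ethers and morpholine captures the π-allyl complexes irreversibly, so that the phenols should be released under near-neutral conditions that spare the epoxide, the exocyclic alkene and the stereocenter.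

**Compound list**
1 | 5-bromo-2,4-dihydroxybenzaldehyde | O=Cc1cc(Br)c(O)cc1O | starting material
2 | ethyl 2-bromo-2-methylpropanoate | CCOC(=O)C(C)(C)Br | starting material
3 | ethyl 2-(2-bromo-4-formyl-5-hydroxyphenoxy)-2-methylpropanoate | CCOC(=O)C(C)(C)Oc1cc(O)c(C=O)cc1Br | intermediate
4 | 4,4,5,5-tetramethyl-2-vinyl-1,3,2-dioxaborolane | C=CB1OC(C)(C)C(C)(C)O1 | starting material
5 | ethyl 2-(4-formyl-5-hydroxy-2-vinylphenoxy)-2-methylpropanoate | CCOC(=O)C(C)(C)Oc1cc(O)c(C=O)cc1C=C | intermediate
6 | allyl bromide | C=CCBr | starting material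
7 | ethyl 2-[5-(allyloxy)-4-formyl-2-vinylphenoxy]-2-methylpropanoate | CCOC(=O)C(C)(C)Oc1cc(OCC=C)c(C=O)cc1C=C | intermediate
8 | 2-[5-(allyloxy)-4-formyl-2-vinylphenoxy]-2-methylpropanoic acid | OC(=O)C(C)(C)Oc1cc(OCC=C)c(C=O)cc1C=C | intermediate
9 | N-hydroxyphthalimide | O=C1c2ccccc2C(=O)N1O | starting material
10 | 1,3-dioxoisoindolin-2-yl 2-[5-(allyloxy)-4-formyl-2-vinylphenoxy]-2-methylpropanoate | O=C(ON1C(=O)c2ccccc2C1=O)C(C)(C)Oc1cc(OCC=C)c(C=O)cc1C=C | intermediate
11 | 7-(allyloxy)-2,2-dimethylchroman-6-carbaldehyde | O=Cc1cc2CCC(C)(C)Oc2cc1OCC=C | intermediate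
12 | methyl 2-(3-bromo-4-hydroxyphenyl)acetate | COC(=O)Cc1ccc(O)c(Br)c1 | starting material
13 | tributyl(3-methylbut-2-en-1-yl)stannane | CCCC[Sn](CCCC)(CCCC)CC=C(C)C | starting material
14 | methyl 2-[4-hydroxy-3-(3-methylbut-2-en-1-yl)phenyl]acetate | COC(=O)Cc1ccc(O)c(CC=C(C)C)c1 | intermediate
15 | methyl 2-[4-(allyloxy)-3-(3-methylbut-2-en-1-yl)phenyl]acetate | COC(=O)Cc1ccc(OCC=C)c(CC=C(C)C)c1 | intermediate
16 | methyl 2-[4-(allyloxy)-3-{[(2R)-3,3-dimethyloxiran-2-yl]methyl}phenyl]acetate | COC(=O)Cc1ccc(OCC=C)c(C[C@H]2OC2(C)C)c1 | intermediate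
17 | methyl glycolate | COC(=O)CO | starting material
18 | 2-methoxy-2-oxoethyl 2-[4-(allyloxy)-3-{[(2R)-3,3-dimethyloxiran-2-yl]methyl}phenyl]acetate | COC(=O)COC(=O)Cc1ccc(OCC=C)c(C[C@H]2OC2(C)C)c1 | intermediate
19 | 3-[4-(allyloxy)-3-{[(2R)-3,3-dimethyloxiran-2-yl]methyl}phenyl]-4-hydroxyfuran-2(5H)-one | O=C1OCC(O)=C1c1ccc(OCC=C)c(C[C@H]2OC2(C)C)c1 | intermediate
20 | 3-[4-(allyloxy)-3-{[(2R)-3,3-dimethyloxiran-2-yl]methyl}phenyl]-5-{[7-(allyloxy)-2,2-dimethylchroman-6-yl](hydroxy)methyl}-4-hydroxyfuran-2(5H)-one (mixture at the two new carbinol centres) | O=C1OC(C(O)c2cc3CCC(C)(C)Oc3cc2OCC=C)C(O)=C1c1ccc(OCC=C)c(C[C@H]2OC2(C)C)c1 | intermediate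
21 | (5Z)-3-[4-(allyloxy)-3-{[(2R)-3,3-dimethyloxiran-2-yl]methyl}phenyl]-5-{[7-(allyloxy)-2,2-dimethylchroman-6-yl]methylidene}-4-hydroxyfuran-2(5H)-one | CC1(C)CCc2cc(/C=C3\OC(=O)C(c4ccc(OCC=C)c(C[C@H]5OC5(C)C)c4)=C3O)c(OCC=C)cc2O1 | intermediate
22 | (5Z)-3-[3-{[(2R)-3,3-dimethyloxiran-2-yl]methyl}-4-hydroxyphenyl]-4-hydroxy-5-[(7-hydroxy-2,2-dimethylchroman-6-yl)methylidene]furan-2(5H)-one | CC1(C)CCc2cc(/C=C3\OC(=O)C(c4ccc(O)c(C[C@H]5OC5(C)C)c4)=C3O)c(O)cc2O1 | target

**Step count.** Total: 11 steps. Longest linear sequence: 7 steps (steps 1–5, 10 and 11).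

**Steps most likely to fail**

Step 5. The process at risk is the fate of the radicals. The benzylic radical formed after ring closure is quenched only slowly by the Hantzsch ester and may add to the vinyl group of a second molecule. The photoreductant may also engage the formyl group. The fallback is a Barton decarboxylation run as a radical chain. It sets out from acid 8, which with 1-hydroxypyridine-2(1H)-thione and DCC (CH2Cl2, 0 °C, dark) should give the thiohydroxamate ester 2-thioxopyridin-1(2H)-yl 2-[5-(allyloxy)-4-formyl-2-vinylphenoxy]-2-methylpropanoate F1. Irradiation of this ester with a tungsten lamp in dilute benzene, with tert-butyl thiol added slowly as a fast hydrogen donor for the benzylic radical, should bring the route back at chroman aldehyde 11 by the same 6-endo closure.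

Step 6. The process at risk is allylic transposition during transmetalation, which would give the branched 2-methylbut-3-en-2-yl isomer, together with sluggish oxidative addition to the electron-rich bromophenol. The fallback sets out from bromide 12. Stille coupling with allyltributylstannane (Pd(PPh3)4, DMF, 100 °C), for which transposition is degenerate, should give methyl 2-(3-allyl-4-hydroxyphenyl)acetate F2. Olefin cross-metathesis of this phenol with 2-methylbut-2-ene, using the second-generation Grubbs catalyst RuCl2(=CHPh)(PCy3)(H2IMes) in CH2Cl2 at 40 °C, should return to prenylphenol 14.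

Step 9. The process at risk is prolonged exposure to excess tert-butoxide. It can isomerise the allyl ether to the prop-1-enyl ether and open the epoxide from the benzylic position while the transesterification is still slow. The fallback separates the two events. It sets out from ester 16, which LiOH (THF/H2O, rt, acidified only to pH 5) should convert into 2-[4-(allyloxy)-3-{[(2R)-3,3-dimethyloxiran-2-yl]methyl}phenyl]acetic acid F3. Alkylation of the carboxylate with methyl bromoacetate (Cs2CO3, DMF, rt) should give the glycolate diester 18, now isolated. A short Dieckmann cyclisation with LiN(SiMe3)2 in THF at −78 °C should come back at tetronic acid 19.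

**Further compounds**
F1 | step 5 | 2-thioxopyridin-1(2H)-yl 2-[5-(allyloxy)-4-formyl-2-vinylphenoxy]-2-methylpropanoate | S=C1C=CC=CN1OC(=O)C(C)(C)Oc1cc(OCC=C)c(C=O)cc1C=C
F2 | step 6 | methyl 2-(3-allyl-4-hydroxyphenyl)acetate | COC(=O)Cc1ccc(O)c(CC=C)c1
F3 | step 9 | 2-[4-(allyloxy)-3-{[(2R)-3,3-dimethyloxiran-2-yl]methyl}phenyl]acetic acid | OC(=O)Cc1ccc(OCC=C)c(C[C@H]2OC2(C)C)c1
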